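## Retrosynthetic overview
1. The oxirane comes last, by exo, OH-guided epoxidation of the ring B alkene of a 1-hydroxybicyclo[3.3.1]non-2-en-9-one. Ring A is the cyclohexane carrying NH-acyl and OH; ring B is the carbocycle carrying OMe.
2. Ring A closes by an intramolecular aldol (ketone α-carbon onto the amido aldehyde). Just before, in the same flask, ring B forms by an α-ketol 1,2-alkenyl shift that enlarges a 1-acyl-4-methoxycyclopent-2-en-1-ol from five to six carbons.
3. The acylcyclopentenol and the aldehyde are stored together as a spiro pyranone hemiacetal. Its C–N bond comes from azide conjugate addition and Staudinger-type amide ligation, and the pyranone from Achmatowicz ring expansion of a furyl carbinol.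
4. The furyl carbinol comes from 2-furyllithium and (S)-4-methoxycyclopent-2-enone, which holds the only bought stereocentre. The side-chain acid comes from 1-bromoheptane, acrolein and malonic acid.
5. Ring order: cyclopentene (bought) → temporary pyranone → ring B (five → six) → ring A → oxirane.

Assumption: (S)-4-hydroxycyclopent-2-en-1-one is bought enantiopure. Centres that are mixtures and are erased or equilibrated later (C7 and C8 of the spiro compounds, the amido-aldehyde carbon of 17 and 18) are left unmarked in the SMILES.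

## Route

Step 1
Reactants: 1 (S)-4-hydroxycyclopent-2-en-1-one
Product: 2 (S)-4-methoxycyclopent-2-en-1-one
Conditions: MeI, Ag2O, CH2Cl2, rt, dark
Reagents that add atoms: iodomethane CI
Why: Purdie-type Williamson methylation under neutral Ag2O conditions alkylates the secondary allylic OH without enolising the β-oxy enone, so the C4 centre (the later C–OMe centre of the target) is carried over unchanged.

Step 2
Reactants: 3 furan; 2 (S)-4-methoxycyclopent-2-en-1-one
Product: 5 (1R,4S)-1-(furan-2-yl)-4-methoxycyclopent-2-en-1-ol, via 2-furyllithium 4 (not isolated)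
Conditions: n-BuLi, THF, 0 °C; then 2, −78 °C; H2O quench
Reagents that add atoms: none
Why: α-Lithiation of furan and 1,2-addition of the hard aryllithium to the enone carbonyl from the face opposite the C4 methoxy group set the tertiary carbinol centre as 1R (OH cis to OMe; the minor epimer is removed by chromatography).

Step 3
Reactants: 5 (1R,4S)-1-(furan-2-yl)-4-methoxycyclopent-2-en-1-ol
Product: 6 (3S,5R)-7-hydroxy-3-methoxy-6-oxaspiro[4.5]deca-1,8-dien-10-one
Conditions: NBS, NaHCO3, THF–H2O, 0 °C
Reagents that add atoms: water O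
Why: In this Achmatowicz oxidative ring expansion the electron-rich furan is oxidised far faster than the cyclopentene flanked by two allylic oxygens, and the tertiary OH traps the enedione as the six-membered hemiacetal with no change at C3 or C5.

Step 4
Reactants: 6 (3S,5R)-7-hydroxy-3-methoxy-6-oxaspiro[4.5]deca-1,8-dien-10-one
Product: 7 (3S,5R)-8-azido-7-hydroxy-3-methoxy-6-oxaspiro[4.5]dec-1-en-10-one
Conditions: NaN3, AcOH, THF–H2O, rt
Reagents that add atoms: sodium azide [Na+].[N-]=[N+]=[N-]
Why: Conjugate (aza-Michael) addition of HN3 to the strongly electrophilic pyranone enone places nitrogen on the β-carbon C8, and the configuration formed here does not matter because this centre is equilibrated in step 8.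

Step 5
Reactants: 8 1-bromoheptane; 9 acrolein
Product: 12 decanal, via heptylmagnesium bromide 10 (not isolated), via dec-1-enyl trimethylsilyl ether 11 (not isolated)
Conditions: Mg, THF; CuBr·SMe2 (5 mol %), TMSCl, DMPU, 9, −78 °C; then 1 M HCl
Reagents that add atoms: none
Why: Copper-catalysed, TMSCl-accelerated conjugate addition of a primary Grignard reagent to acrolein gives the silyl enol ether, which is hydrolysed to the C10 aldehyde, and no stereocentre is formed.

Step 6
Reactants: 12 decanal; 13 malonic acid
Product: 14 (E)-dodec-2-enoic acid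
Conditions: pyridine, piperidine (cat.), rt → 90 °C
Reagents that add atoms: none
Why: Knoevenagel–Doebner condensation with decarboxylation in pyridine gives the thermodynamically preferred E-2-enoic acid.

Step 7
Reactants: 7 (3S,5R)-8-azido-7-hydroxy-3-methoxy-6-oxaspiro[4.5]dec-1-en-10-one; 14 (E)-dodec-2-enoic acid
Product: 16 (E)-N-[(3S,5R)-7-hydroxy-3-methoxy-10-oxo-6-oxaspiro[4.5]dec-1-en-8-yl]dodec-2-enamide, via iminophosphorane 15 (not isolated)
Conditions: PMe3, THF, 0 °C; then 14, toluene, 40 °C
Reagents that add atoms: none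
Why: The Staudinger reaction and direct acylation of the iminophosphorane by the acid (Staudinger–Vilarrasa ligation) form the amide without freeing the self-condensing β-amino ketone, and the E-alkene, ketone and hemiacetal are untouched.

Step 8
Reactants: 16 (E)-N-[(3S,5R)-7-hydroxy-3-methoxy-10-oxo-6-oxaspiro[4.5]dec-1-en-8-yl]dodec-2-enamide
Product: 19 (E)-N-[(1S,4R,5S,6R,7S)-1,6-dihydroxy-4-methoxy-9-oxobicyclo[3.3.1]non-2-en-7-yl]dodec-2-enamide, via open keto aldehyde 17 (not isolated), via ring-enlarged hydroxy aldehyde 18 (not isolated)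
Conditions: Sc(OTf)3 (10 mol %), 2,6-di-tert-butylpyridine (20 mol %), MeCN, 50 °C; then iPr2NEt (30 mol %), 0 °C → rt
Reagents that add atoms: none
Why: Proposed new method: Sc(OTf)3 binds the open-chain share of hemiacetal 16 (17) as a five-membered O,O-chelate with C=O and C–OH syn-coplanar, so both ring bonds at the carbinol carbon flank the carbonyl π* and the alkenyl carbon (a better bridging migrator than the CH2 deactivated by the β-OMe) shifts to the acyl carbon on the face fixed by the 1R centre, which relieves cyclopentene strain and gives 18 with the new tertiary OH cis to OMe (sheltered as its spiro lactol); the added amine then epimerises the amido-aldehyde carbon and forms the scandium enolate, whose only reachable electrophile is that aldehyde, and the chair-like, metal-bridged aldol closes ring A with NH-acyl equatorial and the new OH syn to the bridging C=O, so four centres are set; the closest known reaction types are the Lewis-acid α-ketol (acyloin) ring enlargement of 1-acylcycloalkanols and the aldol closure of 2-(3-oxopropyl)cyclohexanones to bicyclo[3.3.1]nonan-9-ones, neither of which has been shown for alkenyl migration, for pyranose-masked ketols or combined in one flask.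

Step 9
Reactants: 19 (E)-N-[(1S,4R,5S,6R,7S)-1,6-dihydroxy-4-methoxy-9-oxobicyclo[3.3.1]non-2-en-7-yl]dodec-2-enamide
Product: 20 (E)-N-[(1S,2S,4S,5S,6S,7R,8S)-1,7-dihydroxy-5-methoxy-10-oxo-3-oxatricyclo[4.3.1.0(2,4)]decan-8-yl]dodec-2-enamide
Conditions: DMDO (acetone solution), CH2Cl2, 0 °C → rt
Reagents that add atoms: dimethyldioxirane CC1(C)OO1
Why: Neutral electrophilic epoxidation (no Baeyer–Villiger risk for the α-hydroxy ketone, no reaction at the electron-poor enamide) can reach the ring B alkene only from the exo face because ring A blocks the endo face, and this is also the face of the hydrogen-bonding tertiary OH, so both oxirane centres are set cis to OH and OMe.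

## Compound list
1 | (S)-4-hydroxycyclopent-2-en-1-one | O=C1C[C@H](O)C=C1 | starting material
2 | (S)-4-methoxycyclopent-2-en-1-one | O=C1C[C@H](OC)C=C1 | intermediate
3 | furan | c1ccoc1 | starting material
4 | 2-furyllithium | [Li]c1ccco1 | intermediate
5 | (1R,4S)-1-(furan-2-yl)-4-methoxycyclopent-2-en-1-ol (OH cis to OMe) | o1cccc1[C@@]2(O)C[C@H](OC)C=C2 | intermediate
6 | (3S,5R)-7-hydroxy-3-methoxy-6-oxaspiro[4.5]deca-1,8-dien-10-one (anomers at C7) | OC1C=CC(=O)[C@@]2(O1)C[C@H](OC)C=C2 | intermediate
7 | (3S,5R)-8-azido-7-hydroxy-3-methoxy-6-oxaspiro[4.5]dec-1-en-10-one (epimers at C7, C8) | [N-]=[N+]=NC1CC(=O)[C@@]2(OC1O)C[C@H](OC)C=C2 | intermediate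
8 | 1-bromoheptane | CCCCCCCBr | starting material
9 | acrolein | C=CC=O | starting material
10 | heptylmagnesium bromide | CCCCCCC[Mg]Br | intermediate
11 | (E)-dec-1-enyl trimethylsilyl ether | CCCCCCCC/C=C/O[Si](C)(C)C | intermediate
12 | decanal | CCCCCCCCCC=O | intermediate
13 | malonic acid | OC(=O)CC(=O)O | starting material
14 | (E)-dodec-2-enoic acid | CCCCCCCCC/C=C/C(=O)O | intermediate
15 | trimethyliminophosphorane of the 8-amino spiro ketone | CP(C)(C)=NC1CC(=O)[C@@]2(OC1O)C[C@H](OC)C=C2 | intermediate
16 | (E)-N-[(3S,5R)-7-hydroxy-3-methoxy-10-oxo-6-oxaspiro[4.5]dec-1-en-8-yl]dodec-2-enamide | CCCCCCCCC/C=C/C(=O)NC1CC(=O)[C@@]2(OC1O)C[C@H](OC)C=C2 | intermediate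
17 | (E)-N-{4-[(1R,4S)-1-hydroxy-4-methoxycyclopent-2-en-1-yl]-1,4-dioxobutan-2-yl}dodec-2-enamide | CCCCCCCCC/C=C/C(=O)NC(C=O)CC(=O)[C@@]1(O)C[C@H](OC)C=C1 | intermediate
18 | (E)-N-{1-[(1S,4S)-1-hydroxy-4-methoxy-6-oxocyclohex-2-en-1-yl]-3-oxopropan-2-yl}dodec-2-enamide (in equilibrium with its spiro lactol) | CCCCCCCCC/C=C/C(=O)NC(C=O)C[C@@]1(O)C(=O)C[C@H](OC)C=C1 | intermediate
19 | (E)-N-[(1S,4R,5S,6R,7S)-1,6-dihydroxy-4-methoxy-9-oxobicyclo[3.3.1]non-2-en-7-yl]dodec-2-enamide | CCCCCCCCC/C=C/C(=O)N[C@H]1C[C@@]2(O)C(=O)[C@@H]([C@H]1O)[C@H](OC)C=C2 | intermediate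
20 | (E)-N-[(1S,2S,4S,5S,6S,7R,8S)-1,7-dihydroxy-5-methoxy-10-oxo-3-oxatricyclo[4.3.1.0(2,4)]decan-8-yl]dodec-2-enamide (CNP0137540.1) | CCCCCCCCC/C=C/C(=O)N[C@H]1C[C@@]2(O)C(=O)[C@@H]([C@H]1O)[C@H](OC)[C@@H]1O[C@@H]12 | target

## Step count and risks
Total steps: 9. Longest linear sequence: 7 (steps 1, 2, 3, 4, 7, 8, 9). The side chain (steps 5 and 6) joins at step 7.

**Step 8 (the proposed new step).**
- Risks:
  - The ring CH2 may migrate instead of the alkenyl carbon.
  - The side chain of 18 or 19 may shift onward to give the conjugated enone isomer.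
  - The amide may be lost by retro-aza-Michael reaction before the shift.
  - Methanol may be lost by β-elimination during the aldol stage.
- Fallback: it sets out from 16 and takes the aldehyde out of the rearrangement.
  - NaBH(OAc)3 reduces only the aldehyde share of the hemiacetal to the keto diol F1.
  - Stoichiometric Al(OtBu)3 in toluene, the classical chelating promoter for α-ketol ring enlargement, converts it into the ring-enlarged diol F2.
  - TEMPO/PhI(OAc)2 oxidises only the primary alcohol.
  - This comes back to the route at 18, which catalytic DBU in CH2Cl2 closes to 19.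

**Step 4.**
- Risks: the addition is reversible, azide is a good leaving group β to the ketone, and the adduct must still survive step 7.
- Fallback: it sets out from 6 and delivers nitrogen from a tether on the anomeric oxygen.
  - Cl3CC(O)NCO gives the trichloroacetyl carbamate F3.
  - K2CO3 in MeOH strips the trichloroacetyl group to the primary carbamate F4.
  - F4 closes in the same flask by intramolecular aza-Michael addition to the cis-fused oxazolidinone F5.
  - Acylation with 14 (PivCl, Et3N, LiCl) gives the N-acyl oxazolidinone F6.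
  - LiOH in THF–H2O opens the labile anomeric carbamate with decarboxylation.
  - This comes back to the route at 16 and bypasses 7 and 15.

**Step 2.**
- Risks: the small methoxy group gives only modest facial bias, may chelate lithium, and the enone can be enolised.
- Fallback: it sets out from 1 and uses a bulky silyl group as the control element.
  - TBSCl and imidazole give the silyl ether F7.
  - 2-Furyllithium adds anti to the large group to give the silylated furyl carbinol F8.
  - TBAF frees the furyl diol F9.
  - Ag2O/MeI methylates only the secondary OH.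
  - This comes back to the route at 5.

## Further compounds
F1 | step 8 | keto diol, (E)-N-{1-hydroxy-4-[(1R,4S)-1-hydroxy-4-methoxycyclopent-2-en-1-yl]-4-oxobutan-2-yl}dodec-2-enamide | CCCCCCCCC/C=C/C(=O)NC(CO)CC(=O)[C@@]1(O)C[C@H](OC)C=C1
F2 | step 8 | ring-enlarged diol, (E)-N-{1-hydroxy-3-[(1S,4S)-1-hydroxy-4-methoxy-6-oxocyclohex-2-en-1-yl]propan-2-yl}dodec-2-enamide | CCCCCCCCC/C=C/C(=O)NC(CO)C[C@@]1(O)C(=O)C[C@H](OC)C=C1
F3 | step 4 | trichloroacetyl carbamate of 6 at the anomeric oxygen | ClC(Cl)(Cl)C(=O)NC(=O)OC1C=CC(=O)[C@@]2(O1)C[C@H](OC)C=C2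
F4 | step 4 | primary carbamate of 6 at the anomeric oxygen | NC(=O)OC1C=CC(=O)[C@@]2(O1)C[C@H](OC)C=C2
F5 | step 4 | cis-fused oxazolidinone spanning C7–O and C8–N | O=C1NC2CC(=O)[C@@]3(OC2O1)C[C@H](OC)C=C3
F6 | step 4 | N-acyl oxazolidinone carrying the (E)-dodec-2-enoyl group | CCCCCCCCC/C=C/C(=O)N1C2CC(=O)[C@@]3(OC2OC1=O)C[C@H](OC)C=C3
F7 | step 2 | silyl ether, (S)-4-(tert-butyldimethylsilyloxy)cyclopent-2-en-1-one | O=C1C[C@H](O[Si](C)(C)C(C)(C)C)C=C1
F8 | step 2 | silylated furyl carbinol, (1R,4S)-4-(tert-butyldimethylsilyloxy)-1-(furan-2-yl)cyclopent-2-en-1-ol | o1cccc1[C@@]2(O)C[C@H](O[Si](C)(C)C(C)(C)C)C=C2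
F9 | step 2 | furyl diol, (1R,4S)-1-(furan-2-yl)cyclopent-2-ene-1,4-diol | o1cccc1[C@@]2(O)C[C@H](O)C=C2
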